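The route rests on cutting the bond between C1 of the heptane chain and the ipso carbon of ring A (the 3,4-dihydroxy-5-methoxyphenyl ring). It exploits the 1,3,5 pattern C1/O–C3/O–C5. With O5 tied to C1 and C3 as a ketone, C1–C5 become a 2,3-dihydro-4H-pyran-4-one in which C1 is the electrophilic β-carbon. A copper-catalysed conjugate addition of the ring A Grignard reagent to this enantioenriched pyranone joins both halves and completes the carbon skeleton in one operation. The temporary C1–O5 bond is benzylic and para to the oxygen at position 4 of ring A, so it falls with the benzyl ethers on hydrogenolysis. C5 then directs the syn reduction at C3.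

Key step: step 5

Assumption: (R)-BINOL/Ti(OiPr)4 is taken to send the diene to the Re face of the aliphatic aldehyde, the facial sense of the related BINOL–titanium allylation of aldehydes; if the opposite sense is found, (S)-BINOL is used. Chain numbering: C1 is bound to ring A, C7 to ring B (4-hydroxyphenyl).

Step 1
Reactants: 1 1-(benzyloxy)-4-iodobenzene; 2 prop-2-en-1-ol (allyl alcohol)
Product: 3 3-[4-(benzyloxy)phenyl]propanal
Conditions: Pd(OAc)2 (3 mol %), n-Bu4NCl, NaHCO3, DMF, 40 °C
Reagents that add atoms: none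
Why: Mizoroki–Heck arylation of an allylic alcohol under phase-transfer conditions: arylpalladation at the terminal carbon and β-hydride elimination toward the carbinol carbon give the enol and hence the saturated aldehyde, with no stereocentre formed.

Step 2
Reactants: 3 3-[4-(benzyloxy)phenyl]propanal; 4 (E)-1-methoxy-3-(trimethylsilyloxy)buta-1,3-diene (Danishefsky's diene)
Product: 6 (2S)-2-{2-[4-(benzyloxy)phenyl]ethyl}-2,3-dihydro-4H-pyran-4-one, via Mukaiyama aldol adduct 5 (not isolated)
Conditions: (R)-BINOL (20 mol %), Ti(OiPr)4 (10 mol %), 4 Å MS, Et2O, −20 °C; then CF3CO2H, CH2Cl2, 0 °C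
Reagents that add atoms: none
Why: BINOL–titanium-catalysed formal hetero-Diels–Alder reaction (Mukaiyama aldol addition, then acid-induced oxa-Michael closure with loss of methanol): the chiral Lewis acid should expose the Re face of the aldehyde and so set the later C5 as S, with enantiomeric purity checked at 6 and raised by recrystallisation if needed.

Step 3
Reactants: 7 5-bromo-2-hydroxy-3-methoxybenzaldehyde
Product: 9 5-bromo-3-methoxybenzene-1,2-diol, via aryl formate 8 (not isolated)
Conditions: 30 % aq H2O2, NaOH, H2O–THF, 0 °C to rt, N2; then aq HCl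
Reagents that add atoms: hydrogen peroxide, OO
Why: Dakin oxidation: hydroperoxide adds to the aldehyde ortho to the phenoxide, aryl migration gives formate 8, and this is saponified in the flask, which leaves bromine para to the central oxygen exactly where C1 must be attached.

Step 4
Reactants: 9 5-bromo-3-methoxybenzene-1,2-diol
Product: 10 1,2-bis(benzyloxy)-5-bromo-3-methoxybenzene
Conditions: BnBr (2.2 equiv), K2CO3, DMF, rt to 50 °C, N2
Reagents that add atoms: benzyl bromide, BrCc1ccccc1
Why: Williamson ether synthesis on both acidic catechol hydroxyl groups, which masks them with the same hydrogenolysable group that ring B carries.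

Step 5
Reactants: 10 1,2-bis(benzyloxy)-5-bromo-3-methoxybenzene; 6 (2S)-2-{2-[4-(benzyloxy)phenyl]ethyl}-2,3-dihydro-4H-pyran-4-one
Product: 13 (2R,6S)-2-[3,4-bis(benzyloxy)-5-methoxyphenyl]-6-{2-[4-(benzyloxy)phenyl]ethyl}oxan-4-one, via aryl Grignard reagent 11 (not isolated), via silyl enol ether 12 (not isolated)
Conditions: 10 (1.5 equiv), Mg turnings, THF, reflux; added to 6, CuBr·SMe2 (10 mol %), Me3SiCl (2 equiv), THF, −78 to −40 °C; then 1 M HCl, THF, 0 °C
Reagents that add atoms: none
Why: Transmetalation of 11 to monovalent copper gives an arylcuprate that binds the C1=C2 bond of the vinylogous ester 6; chlorosilane-assisted oxidative addition at C1 gives a trivalent copper β-adduct, reductive elimination forms the C1–C(ipso, ring A) bond, and the enolate is trapped as 12, which dilute acid hydrolyses to ketone 13. The closest known reaction type is the copper-catalysed, chlorosilane-accelerated conjugate addition of Grignard reagents to enones, which is established for 2,3-dihydro-4H-pyran-4-ones, including glycal-derived enones on the way to aryl C-glycosides. No ring is closed; the oxane ring already present serves only as a temporary tether between O5 and C1. The one new stereocentre, C1, is controlled by the C5 substituent: axial attack on the half-chair with the C5 side chain pseudo-equatorial should give the 2,6-trans oxanone, but step 6 erases this centre, so either epimer serves. The step needs 1,4- over 1,2-addition, and it needs addition to outrun deprotonation at C4, which would expel O5 and endanger C5. The donor oxygen that deactivates the carbonyl group, the unsubstituted β-carbon C1, the soft cuprate with Me3SiCl and the low temperature secure this, and the site on ring A is fixed by the bromine of 10.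

Step 6
Reactants: 13 (2R,6S)-2-[3,4-bis(benzyloxy)-5-methoxyphenyl]-6-{2-[4-(benzyloxy)phenyl]ethyl}oxan-4-one
Product: 16 (5S)-1-(3,4-dihydroxy-5-methoxyphenyl)-5-hydroxy-7-(4-hydroxyphenyl)heptan-3-one, via triphenol oxanone 14 (not isolated), via ring-opened enone 15 (not isolated)
Conditions: H2 (4 bar), Pd(OH)2/C, EtOH–EtOAc, AcOH (5 vol %), rt
Reagents that add atoms: none
Why: Catalytic hydrogenolysis of benzylic C–O bonds: the three benzyl ethers should fall first to give 14, in which the C1–O5 bond is a p-hydroxybenzyl ether β to the C3 ketone and so opens either directly on palladium or by retro-oxa-Michael reaction to enone 15, whose C1=C2 bond is hydrogenated irreversibly, while C5 keeps its C–O bond and the dialkyl ketone is inert to palladium.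

Step 7
Reactants: 16 (5S)-1-(3,4-dihydroxy-5-methoxyphenyl)-5-hydroxy-7-(4-hydroxyphenyl)heptan-3-one
Product: 18 (3R,5S)-1-(3,4-dihydroxy-5-methoxyphenyl)-7-(4-hydroxyphenyl)heptane-3,5-diol, via diethylboron chelate 17 (not isolated)
Conditions: Et2BOMe (4 equiv), THF–MeOH (4:1), −78 °C, Ar; NaBH4, −78 °C; pH 7 buffer, then repeated evaporation from MeOH
Reagents that add atoms: none
Why: Narasaka–Prasad reduction: Et2BOMe ties the C5 hydroxyl group and the C3 carbonyl group into the six-membered chelate 17, whose half-chair with the C5 side chain pseudo-equatorial takes external hydride along the axial trajectory, which should set C3 as R (syn to C5), while the phenols bind the excess boron reagent only reversibly.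

Compound list
1 | 1-(benzyloxy)-4-iodobenzene | Ic1ccc(OCc2ccccc2)cc1 | starting material
2 | prop-2-en-1-ol (allyl alcohol) | C=CCO | starting material
3 | 3-[4-(benzyloxy)phenyl]propanal | O=CCCc1ccc(OCc2ccccc2)cc1 | intermediate
4 | (E)-1-methoxy-3-(trimethylsilyloxy)buta-1,3-diene (Danishefsky's diene) | CO/C=C/C(=C)O[Si](C)(C)C | starting material
5 | (1E,5S)-7-[4-(benzyloxy)phenyl]-1-methoxy-5-(trimethylsilyloxy)hept-1-en-3-one | CO/C=C/C(=O)C[C@@H](O[Si](C)(C)C)CCc1ccc(OCc2ccccc2)cc1 | intermediate
6 | (2S)-2-{2-[4-(benzyloxy)phenyl]ethyl}-2,3-dihydro-4H-pyran-4-one | O=C1C=CO[C@@H](CCc2ccc(OCc3ccccc3)cc2)C1 | intermediate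
7 | 5-bromo-2-hydroxy-3-methoxybenzaldehyde | COc1cc(Br)cc(C=O)c1O | starting material
8 | 5-bromo-2-hydroxy-3-methoxyphenyl formate | COc1cc(Br)cc(OC=O)c1O | intermediate
9 | 5-bromo-3-methoxybenzene-1,2-diol | COc1cc(Br)cc(O)c1O | intermediate
10 | 1,2-bis(benzyloxy)-5-bromo-3-methoxybenzene | COc1cc(Br)cc(OCc2ccccc2)c1OCc1ccccc1 | intermediate
11 | [3,4-bis(benzyloxy)-5-methoxyphenyl]magnesium bromide | COc1cc([Mg]Br)cc(OCc2ccccc2)c1OCc1ccccc1 | intermediate
12 | {[(2S,6R)-6-[3,4-bis(benzyloxy)-5-methoxyphenyl]-2-{2-[4-(benzyloxy)phenyl]ethyl}-3,6-dihydro-2H-pyran-4-yl]oxy}trimethylsilane (2,6-trans) | C[Si](C)(C)OC1=C[C@H](c2cc(OC)c(OCc3ccccc3)c(OCc3ccccc3)c2)O[C@@H](CCc2ccc(OCc3ccccc3)cc2)C1 | intermediate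
13 | (2R,6S)-2-[3,4-bis(benzyloxy)-5-methoxyphenyl]-6-{2-[4-(benzyloxy)phenyl]ethyl}oxan-4-one (2,6-trans) | O=C1C[C@H](c2cc(OC)c(OCc3ccccc3)c(OCc3ccccc3)c2)O[C@@H](CCc2ccc(OCc3ccccc3)cc2)C1 | intermediate
14 | (2R,6S)-2-(3,4-dihydroxy-5-methoxyphenyl)-6-[2-(4-hydroxyphenyl)ethyl]oxan-4-one | O=C1C[C@H](c2cc(OC)c(O)c(O)c2)O[C@@H](CCc2ccc(O)cc2)C1 | intermediate
15 | (1E,5S)-1-(3,4-dihydroxy-5-methoxyphenyl)-5-hydroxy-7-(4-hydroxyphenyl)hept-1-en-3-one | COc1cc(/C=C/C(=O)C[C@@H](O)CCc2ccc(O)cc2)cc(O)c1O | intermediate
16 | (5S)-1-(3,4-dihydroxy-5-methoxyphenyl)-5-hydroxy-7-(4-hydroxyphenyl)heptan-3-one | COc1cc(CCC(=O)C[C@@H](O)CCc2ccc(O)cc2)cc(O)c1O | intermediate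
17 | O5-diethylboryl derivative (chelate) of 16 | CCB(CC)O[C@@H](CCc1ccc(O)cc1)CC(=O)CCc1cc(O)c(O)c(OC)c1 | intermediate
18 | (3R,5S)-1-(3,4-dihydroxy-5-methoxyphenyl)-7-(4-hydroxyphenyl)heptane-3,5-diol (syn diol) | COc1cc(CC[C@@H](O)C[C@@H](O)CCc2ccc(O)cc2)cc(O)c1O | target

Total step count: 7
Longest linear sequence: 5 steps (steps 1, 2, 5, 6, 7; the ring A branch, steps 3, 4, 5, 6, 7, is equally long)

Steps most likely to fail

Step 5. The Grignard reagent may add 1,2 to the carbonyl group before copper takes it up. It may also deprotonate C4, so that O5 is expelled and the ring opens. The fallback sets out from 10 and replaces the basic organomagnesium/copper system by a catalytic carbometalation with an isolated boron nucleophile in aqueous medium. Bromine–lithium exchange (n-BuLi, THF, −78 °C), B(OiPr)3 and acidic work-up should give [3,4-bis(benzyloxy)-5-methoxyphenyl]boronic acid F1. A Hayashi–Miyaura 1,4-addition of F1 to 6 ([Rh(cod)Cl]2, KOH, dioxane–H2O, 40 °C) inserts the C1=C2 bond into an aryl–rhodium bond, and water protonates the resulting rhodium enolate. This forms the same C1–aryl bond and comes back to the route at 13.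

Step 6. After loss of the benzyl groups the ring C1–O5 bond may resist cleavage, or the β-hydroxy ketone may lose water. The fallback sets out from 13 and uses the ring as a stereochemical template before opening it ionically.
- Acid equilibration (Amberlyst-15, CH2Cl2, rt; retro-oxa-Michael/oxa-Michael) should converge on the diequatorial 2,6-cis oxan-4-one F2.
- LiBH(s-Bu)3 (L-Selectride, THF, −78 °C) attacks from the equatorial side and should give the axial oxan-4-ol F3, which already holds the syn C3/C5 relationship.
- Ionic hydrogenation (Et3SiH, BF3·OEt2, CH2Cl2, −78 to −20 °C) ionises C1–O5 to the p-benzyloxybenzyl cation and reduces it to the tri-O-benzyl syn-diol F4.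
- Plain debenzylation (H2, Pd/C, EtOAc–EtOH) comes back to the route at 18, bypassing 16.

Step 7. The catechol of ring A may sequester the boron reagent, so that chelation control and hence facial selectivity erode. The electron-rich ring may also suffer oxidation in the basic medium. The fallback sets out from 16 and masks the phenols first. TBSCl (3.3 equiv), imidazole, DMF, 0 °C should silylate the three acidic phenols ahead of the hydrogen-bonded secondary alcohol and give the tris(TBS) hydroxy ketone F5. The same chelation-controlled reduction then meets only the β-hydroxy ketone and should give the tris(TBS) syn-diol F6. Et3N·3HF in THF at rt removes the silyl groups under non-basic conditions and comes back to the route at 18.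

Further compounds
F1 | step 5 | [3,4-bis(benzyloxy)-5-methoxyphenyl]boronic acid | COc1cc(B(O)O)cc(OCc2ccccc2)c1OCc1ccccc1
F2 | step 6 | (2S,6S)-2-[3,4-bis(benzyloxy)-5-methoxyphenyl]-6-{2-[4-(benzyloxy)phenyl]ethyl}oxan-4-one (2,6-cis) | O=C1C[C@@H](c2cc(OC)c(OCc3ccccc3)c(OCc3ccccc3)c2)O[C@@H](CCc2ccc(OCc3ccccc3)cc2)C1
F3 | step 6 | (2S,4S,6S)-2-[3,4-bis(benzyloxy)-5-methoxyphenyl]-6-{2-[4-(benzyloxy)phenyl]ethyl}oxan-4-ol (2,6-cis, 4-OH axial) | O[C@@H]1C[C@@H](c2cc(OC)c(OCc3ccccc3)c(OCc3ccccc3)c2)O[C@@H](CCc2ccc(OCc3ccccc3)cc2)C1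
F4 | step 6 | (3R,5S)-1-[3,4-bis(benzyloxy)-5-methoxyphenyl]-7-[4-(benzyloxy)phenyl]heptane-3,5-diol | COc1cc(CC[C@@H](O)C[C@@H](O)CCc2ccc(OCc3ccccc3)cc2)cc(OCc2ccccc2)c1OCc1ccccc1
F5 | step 7 | (5S)-1-{3,4-bis[(tert-butyldimethylsilyl)oxy]-5-methoxyphenyl}-7-{4-[(tert-butyldimethylsilyl)oxy]phenyl}-5-hydroxyheptan-3-one | COc1cc(CCC(=O)C[C@@H](O)CCc2ccc(O[Si](C)(C)C(C)(C)C)cc2)cc(O[Si](C)(C)C(C)(C)C)c1O[Si](C)(C)C(C)(C)C
F6 | step 7 | (3R,5S)-1-{3,4-bis[(tert-butyldimethylsilyl)oxy]-5-methoxyphenyl}-7-{4-[(tert-butyldimethylsilyl)oxy]phenyl}heptane-3,5-diol | COc1cc(CC[C@@H](O)C[C@@H](O)CCc2ccc(O[Si](C)(C)C(C)(C)C)cc2)cc(O[Si](C)(C)C(C)(C)C)c1O[Si](C)(C)C(C)(C)C
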